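(The earlier runs and the new flask are calculated on assumed constants.)

In a one-step world Q + Z gives E and nothing takes E away, so with Z held fixed a larger charge of Q gives a larger [E], up to the charge of Z.

| flask | Q | Z | remark | time |
|---|---|---|---|---|
| ash | 2.2 mM | 10 mM | run made earlier |  |
| alder | 6.7 mM | 10 mM | run made earlier |  |
| maple | 14 mM | 10 mM | run made earlier |  |
| north-east | 2.0 mM | 10.0 mM |  | 30 min |
| north | 6.0 mM | 10.0 mM |  | 30 min |
| south-west | 20 mM | 10.0 mM |  | 30 min |

| run | time / min | E / % | Q / % |
|---|---|---|---|
| ash | 4.00 | 33.4 | 32.8 |
| ash | 10.0 | 39.1 | 11.7 |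
| ash | 20.0 | 34.5 | 8.3 |
| ash | 30.0 | 30.0 | 7.8 |
| alder | 2.50 | 20.6 | 48.6 |
| alder | 6.00 | 24.3 | 23.6 |
| alder | 12.0 | 21.2 | 11.6 |
| alder | 30.0 | 15.3 | 5.0 |
| maple | 2.50 | 12.5 | 52.5 |
| maple | 6.00 | 11.7 | 30.1 |
| maple | 12.0 | 8.1 | 17.2 |
| maple | 30.0 | 3.5 | 9.2 |

(standard deviation of a reading: 0.5 percentage points)

- "hardly changes" means that all values lie within two and a half points (for a concentration: within two and a half percent of the largest)
- a reading of Q is of its free form alone

1. [E] at the end for north-east, north, south-west, in this order
2. the course of these numbers from the first flask to the last (hardly changes / rises all the way / falls, then rises / falls all the way / rises, then falls)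

But after 30 min the ash run holds 30.0% of the Q charged as E, alder 15.3% and maple 3.5%, so across these runs the percentage falls as the charge grows. [E] is therefore the charge times a falling percentage, and I solve the two ends apart: at small charges the charge leads, and at large ones the fall leads. To join them I let ln(percentage) drop in a straight line with the charge. From alder to maple, the line reads 4.95 mM: this is my loss scale, the extra Q over which ln(percentage) drops by one. Charge times such a falling exponential peaks where the charge equals the scale, and north stands close to that, so I expect a rise and then a fall. Carried on from maple, the line gives south-west 1.04%, or 0.208 mM, a loose estimate, for it is an extrapolation and maple's 3.5% carries a scatter of 0.5 percentage points.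

The forecast gives 0.6 mM, 1 mM and 0.2 mM, with the course rises, then falls, and judges that “E is probably consumed by something tied to Q or its by-products”.

The flasks give 0.617 mM, 0.966 mM and 0.214 mM, and the course is rises, then falls.

    Q + Z ⇌ E (K = 430 M⁻¹, k = 0.320 M⁻¹ s⁻¹)
    Q + Z ⇌ X (K = 590 M⁻¹, k = 0.200 M⁻¹ s⁻¹)
    Q + E → D (k = 0.700 M⁻¹ s⁻¹)

From north-east to south-west, the loss scale reads 5.35 mM. The step Q + E → D is a part of that loss: a south-west run without this step ends at 4.62 mM instead of 0.214 mM, and the course changes. The north-east run without it ends at 0.903 mM, so the scale without the step stretches beyond the south-west charge, to 26.8 mM.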